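## Analysis of the target

Compound 18, the target CNP0039507.0, is a linear and fully aromatic trimer in which three benzene rings are joined by two diaryl ether oxygens, and it has no stereocentre, so every selectivity question is one of position. Ring A is a 3,5-dihydroxyphenyl group, ring B carries the ring A oxygen at B1 between hydroxyls at B2 and B6 and the ring C oxygen at B4, and ring C carries the ether oxygen at C1, hydroxyls at C2, C4 and C6, hydrogen at C3 and bromine at C5. The seven free phenols on three phloroglucinol-type rings make the compound air-sensitive and strongly nucleophilic at carbon. The bromine sits on an electron-rich ring where acid can remove or shift it and where hydrogenolysis would cleave it, which rules out benzyl ethers removed with hydrogen. The synthesis is hard for two reasons: each ether oxygen is bonded on one side to a carbon flanked by two oxygenated carbons, B1 and C1, which is the worst case for metal-mediated aryl ether formation, and one bromine must be placed on one of three rings of similar reactivity. The plan is built on ring C, where C6, C1 and C2 form a run of three neighbouring oxygenated carbons whose middle member C1 holds the ether, the same pattern as the oxygenated carbons of a squaric acid diester, while C3 maps onto the second squarate carbonyl carbon after reduction and C4 with its oxygen together with C5 onto a 1-alkoxyvinyl unit. Without its bromine, ring C has a local mirror plane through C1 and C4, so C3 and C5 are equivalent in the fully deprotected triol.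

## Retrosynthetic reasoning

**18 to 17.** The last disconnection cuts the six O–alkyl bonds (four methyl, one ethyl, one isopropyl) of the bromophenol 17. Simple alkyl ethers are chosen because they survive every earlier step and fall together to one Lewis acid, without reductive conditions that would endanger the C–Br bond. The forward step must cleave sp3 C–O bonds only and leave the two diaryl ether bonds and the bromide alone.

**17 to 16.** The C5–Br bond is cut next. Bromination is placed before deprotection because only at the stage of phenol 16 is ring C different from rings A and B: it alone has a free hydroxyl, at C6. The forward step must brominate ring C only; whether it goes to C5 or C3 does not matter for 18.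

**16 to 11 and 12.** Ring C is cut at C3–C4 and C5–C6, giving the 4-chlorocyclobutenone 11 and the stannane 12. This is preferred to an aryl ether coupling at C1, which would have to join an oxygen to a carbon flanked by two oxygenated carbons. The aryloxy group instead travels through the ring synthesis as a substituent, and the bonding sequence alone decides where each oxygen ends up. The forward reaction is a cross-coupling at the sp3 carbon of 11, followed by ring opening of the alkenylcyclobutenone 13 to the ketene 14 and closure to 15, which tautomerises to 16.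

**11 to 10 to 9.** The C–Cl bond of 11 is traced to the alcohol 10, and its C–H bond to the dione 9. The reduction must pick the carbonyl next to the isopropoxy-bearing carbon, so that the surviving carbonyl is the one next to the aryloxy carbon. The chlorination must be non-acidic, because 10 is a vinylogous hemiacetal-type system that loses an oxygen substituent under acid.

**9 to 8 and 5; 8 to 7 to 6.** The C1–O bond of the future ring C is cut at the squarate stage. There it is an addition–elimination of the phenol 5 at the vinylogous acid chloride 8, not an aryl coupling, so flanking substituents do not hinder it. Chloride 8 comes from squaryl dichloride 7 by one alcoholysis, and 7 from squaric acid 6.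

**5 to 3 to 1 and 2.** The ring A–ring B ether is cut at B1–O. In the forward direction the hindered partner is the electrophile 1, whose bromide is activated by the para aldehyde, and the unhindered phenol 2 is the nucleophile. The aldehyde of 3 then serves as a masked hydroxyl: oxidation through the formate 4 reveals the phenol 5 at B4.

## Alternatives that were turned down

**Alternative 1: ring A by cycloaddition.** Ring A would be cut into two pieces, the diene 1-methoxy-1,3-bis(trimethylsilyloxy)buta-1,3-diene A1 and the alkyne methyl 3-[4-(benzyloxy)-2,6-dimethoxyphenoxy]prop-2-ynoate A2. In the forward key step the CH2 end of A1 would bond to the aryloxy-bearing carbon of A2 and the ketene acetal carbon of A1 to the ester-bearing carbon. Loss of a silyl ether would then aromatise the adduct to methyl 2-[4-(benzyloxy)-2,6-dimethoxyphenoxy]-4,6-dihydroxybenzoate A3.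
- For: polarity dictates the regiochemistry. The hindered ring A–ring B ether is made on an alkyne carbon and not by aryl coupling, which is at least as good as step 1 of the chosen route.
- Against: ring A is the one ring that can be bought with its oxygens in place, as 2. The salicylate A3 carries an ester that must be hydrolysed and decarboxylated, and two new phenols to protect. The push–pull ynoate A2 is a sluggish, hydration-prone dienophile. The hard parts (the ether at C1 of ring C, ring C itself and the bromine) are untouched.
- Comparison: it spends its key step on the easiest ring, whereas the chosen strategy spends it on the ring that holds both the hindered ether and the bromine.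

**Alternative 2: ring B by Claisen cyclisation.** Ring B would be cut between B1 and B6, which leads back to an open-chain enoate, methyl (2E)-3-(3-bromo-2,4,6-trimethoxyphenoxy)-6-(3,5-dimethoxyphenoxy)-5-oxohex-2-enoate A5. The enoate A5 would be assembled from 3-bromo-2,4,6-trimethoxyphenol A4 and 2. A strong base would enolise the aryloxymethyl ketone of A5, and the C6 carbanion would attack the ester carbonyl to give 5-(3-bromo-2,4,6-trimethoxyphenoxy)-2-(3,5-dimethoxyphenoxy)benzene-1,3-diol A6.
- For: it is the most convergent plan. Both ether bonds come from simple O-alkylation or conjugate addition of phenols, and the bromine arrives in the building block A4, so no late ring-selective bromination is needed. On these points it is stronger than the chosen route, and only a global demethylation of A6 follows the key step.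
- Against: in A5 the C4 methylene, between the enol ether carbon and the ketone, is more acidic than C6, so the productive enolate is the minor one. The β-aryloxy enoate A5 can also lose its aryloxide by addition–elimination with any nucleophilic base, and its E geometry, which closure needs, must be secured. A4 itself requires a selective monobromination.
- Comparison: the chosen strategy is longer, but its ring-forming events are irreversible pericyclic steps whose regiochemistry follows from the bonding sequence and not from the site of enolisation.

**Alternative 3: ring C by double Claisen condensation.** Ring C would be cut at C2–C3 and C5–C6 into dimethyl 2-[4-(3,5-dimethoxyphenoxy)-3,5-dimethoxyphenoxy]propanedioate A7, which would be made from 5, and dimethyl 3-oxopentanedioate A8. Methoxide-mediated double condensation would give dimethyl 5-[4-(3,5-dimethoxyphenoxy)-3,5-dimethoxyphenoxy]-2,4,6-trihydroxybenzene-1,3-dicarboxylate A9.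
- For: classical phloroglucinol chemistry, cheap, free of tin and palladium, and shorter to ring C than the squarate sequence. On step count and cost it is stronger.
- Against: both ester carbonyls of A7 sit next to a carbon that carries a bulky aryloxy group, A8 condenses readily with itself, and retro-Claisen cleavage is open at every stage. The diester A9 then needs double hydrolysis and decarboxylation. That gives a ring C with three free hydroxyls and two equivalent nucleophilic sites, where over-bromination is the natural outcome.
- Comparison: the chosen strategy delivers ring C with one free hydroxyl and no groups to excise, which is what makes a single bromination controllable.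

Key step: step 8

## Route

Remark: because C3 and C5 of ring C become equivalent once all ethers are cleaved, bromination of 16 at either position leads to 18. The route is written for C5, ortho to the free hydroxyl. Compounds 10, 11 and 13 are racemic; their single stereocentre is destroyed in step 8.

Step 1
Reactants: 1 4-bromo-3,5-dimethoxybenzaldehyde; 2 3,5-dimethoxyphenol
Product: 3 4-(3,5-dimethoxyphenoxy)-3,5-dimethoxybenzaldehyde
Conditions: CuI (10 mol %), N,N-dimethylglycine hydrochloride (30 mol %), Cs2CO3, 1,4-dioxane, 100 °C
Reagents that add atoms: none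
Why: Ullmann-type diaryl ether synthesis; the bromide is activated by the para formyl group, the nucleophile 2 is unhindered, and the tertiary amino acid ligand cannot condense with the aldehyde.

Step 2
Reactants: 3 4-(3,5-dimethoxyphenoxy)-3,5-dimethoxybenzaldehyde
Product: 5 4-(3,5-dimethoxyphenoxy)-3,5-dimethoxyphenol, via aryl formate 4 (not isolated)
Conditions: mCPBA, CH2Cl2, 0 °C to rt; then MeOH, cat. K2CO3, rt
Reagents that add atoms: 3-chloroperoxybenzoic acid (mCPBA), OOC(=O)c1cccc(Cl)c1
Why: Dakin-type Baeyer–Villiger oxidation; the electron-rich aryl group migrates in the peracid adduct to give formate 4, and methanolysis releases the phenol.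

Step 3
Reactants: 6 squaric acid (3,4-dihydroxycyclobut-3-ene-1,2-dione)
Product: 7 squaryl dichloride (3,4-dichlorocyclobut-3-ene-1,2-dione)
Conditions: (COCl)2 (2.2 equiv), cat. DMF, CH2Cl2, 0 °C to reflux
Reagents that add atoms: oxalyl chloride, ClC(=O)C(Cl)=O
Why: Vilsmeier-type activation turns the two vinylogous acid hydroxyls into vinylogous acid chlorides; this is the standard preparation of 7.

Step 4
Reactants: 7 squaryl dichloride
Product: 8 3-chloro-4-isopropoxycyclobut-3-ene-1,2-dione
Conditions: i-PrOH (1.0 equiv), Et2O, 0 °C to rt
Reagents that add atoms: propan-2-ol, CC(C)O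
Why: Addition–elimination at one vinylogous acid chloride carbon; the alkoxy group introduced deactivates the second chloride, so one equivalent of alcohol should stop at the mono-ester.

Step 5
Reactants: 8 3-chloro-4-isopropoxycyclobut-3-ene-1,2-dione; 5 4-(3,5-dimethoxyphenoxy)-3,5-dimethoxyphenol
Product: 9 3-[4-(3,5-dimethoxyphenoxy)-3,5-dimethoxyphenoxy]-4-isopropoxycyclobut-3-ene-1,2-dione
Conditions: i-Pr2NEt (1.1 equiv), CH2Cl2, −40 to 0 °C
Reagents that add atoms: none
Why: Acylation-like addition–elimination of the phenoxide at the chloride-bearing carbon, chloride being a far better leaving group than isopropoxide; base and low temperature favour O-attack over C-attack by the electron-rich phenol. This forms the future C1–O bond of ring C without an aryl coupling.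

Step 6
Reactants: 9 3-[4-(3,5-dimethoxyphenoxy)-3,5-dimethoxyphenoxy]-4-isopropoxycyclobut-3-ene-1,2-dione
Product: 10 2-[4-(3,5-dimethoxyphenoxy)-3,5-dimethoxyphenoxy]-4-hydroxy-3-isopropoxycyclobut-2-en-1-one (racemic)
Conditions: LiAlH(Ot-Bu)3 (1.1 equiv), THF, −78 °C; aq. NaH2PO4/Na2HPO4 (pH 7)
Reagents that add atoms: none
Why: 1,2-Reduction of a squarate ester by a bulky alkoxyaluminium hydride. The carbonyl next to the isopropoxy carbon is vinylogous to the weaker donor (aryloxy) and so is the more electrophilic, and the product keeps the better-stabilised vinylogous isopropyl ester, so kinetic and thermodynamic preferences should agree. The new stereocentre is formed without control and is removed in step 8.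

Step 7
Reactants: 10 2-[4-(3,5-dimethoxyphenoxy)-3,5-dimethoxyphenoxy]-4-hydroxy-3-isopropoxycyclobut-2-en-1-one
Product: 11 4-chloro-2-[4-(3,5-dimethoxyphenoxy)-3,5-dimethoxyphenoxy]-3-isopropoxycyclobut-2-en-1-one (racemic)
Conditions: PPh3, CCl4, CH2Cl2, 0 °C to rt; used without storage
Reagents that add atoms: carbon tetrachloride, ClC(Cl)(Cl)Cl
Why: Appel reaction; chloride displaces the alkoxyphosphonium group under neutral conditions, which avoids the acid-induced 1,3-transposition and loss of an oxygen substituent that 4-hydroxycyclobutenones undergo.

Step 8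
Reactants: 11 4-chloro-2-[4-(3,5-dimethoxyphenoxy)-3,5-dimethoxyphenoxy]-3-isopropoxycyclobut-2-en-1-one; 12 tributyl(1-ethoxyvinyl)stannane
Product: 16 2-[4-(3,5-dimethoxyphenoxy)-3,5-dimethoxyphenoxy]-5-ethoxy-3-isopropoxyphenol, via ethoxyvinylcyclobutenone 13 (not isolated), via dienylketene 14 (not isolated), via cyclohexadienone 15 (not isolated)
Conditions: PdCl2(PhCN)2 (5 mol %), tri(2-furyl)phosphine (10 mol %), 12 (1.3 equiv), 1,4-dioxane, 50 to 100 °C
Reagents that add atoms: none
Why: The divalent palladium precatalyst is reduced by the stannane to zerovalent palladium, which inserts into the allylic, α-keto C–Cl bond of 11, the only carbon–halogen bond present because the aryl bromide is introduced later; transmetalation from 12 and reductive elimination then give 13 (Stille coupling, C3–C4 bond of ring C). On warming, 13 undergoes conrotatory 4π electrocyclic ring opening to ketene 14, and a thermal disrotatory 6π electrocyclisation joins the ketene carbon to the vinyl CH2 (C5–C6 bond), closing the six-membered ring C as dienone 15, which tautomerises to the phenol 16. The closest known reaction type is the palladium-catalysed coupling of 4-chlorocyclobutenones with alkenylstannanes that delivers phenols directly, and only the 2-aryloxy-3-alkoxy substitution is new. No stereocentre is formed, and the racemic centre of 11 and 13 becomes the sp2 carbon C3. The substitution pattern of 16 follows from the order of the atoms alone: the ketene carbon ends up as C6 and carries the hydroxyl, the carbons bearing the aryloxy and isopropoxy groups end up as C1 and C2, and the two stannane carbons end up as C4, with its ethoxy group, and C5. Two selectivities are needed. The first is bond formation at the chlorine-bearing terminus of the oxocyclobutenyl–palladium species, which is favoured because it restores the conjugated vinylogous ester, and coupling at the other terminus would still lead to a phenol with the same 1-aryloxy-2,4,6-trioxygenated ring C. The second is inward rotation of the ethoxyvinyl group on ring opening, which the substrate secures because the opening is reversible, so the ketene with the vinyl group on the wrong side recloses to 13 and only the isomer with the vinyl group cis to the ketene carbon is consumed by the 6π closure.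

Step 9
Reactants: 16 2-[4-(3,5-dimethoxyphenoxy)-3,5-dimethoxyphenoxy]-5-ethoxy-3-isopropoxyphenol
Product: 17 2-bromo-6-[4-(3,5-dimethoxyphenoxy)-3,5-dimethoxyphenoxy]-3-ethoxy-5-isopropoxyphenol
Conditions: NBS (1.0 equiv), i-Pr2NH (10 mol %), CH2Cl2, −78 to −40 °C
Reagents that add atoms: N-bromosuccinimide, O=C1CCC(=O)N1Br
Why: Amine-catalysed ortho-bromination of a phenol (electrophilic aromatic substitution); the free, hydrogen-bonded phenol of ring C should react far faster at low temperature than the ether-only rings A and B. C5, between the hydroxyl and the ethoxy group, is the less hindered site, and attack at C3 would converge on the same final product.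

Step 10
Reactants: 17 2-bromo-6-[4-(3,5-dimethoxyphenoxy)-3,5-dimethoxyphenoxy]-3-ethoxy-5-isopropoxyphenol
Product: 18 4-bromo-2-[4-(3,5-dihydroxyphenoxy)-3,5-dihydroxyphenoxy]benzene-1,3,5-triol (CNP0039507.0)
Conditions: BBr3 (10 equiv), CH2Cl2, −78 °C to rt; then H2O, 0 °C, under argon
Reagents that add atoms: none
Why: Lewis acid ether cleavage; boron coordinates each alkyl aryl ether oxygen and bromide removes the methyl, ethyl and isopropyl groups at their sp3 carbons. The diaryl ether bonds and the aryl bromide offer no sp3 carbon for attack and should persist.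

## Compound list

1 | 4-bromo-3,5-dimethoxybenzaldehyde | COc1cc(C=O)cc(OC)c1Br | starting material
2 | 3,5-dimethoxyphenol | COc1cc(O)cc(OC)c1 | starting material
3 | 4-(3,5-dimethoxyphenoxy)-3,5-dimethoxybenzaldehyde | COc1cc(OC)cc(Oc2c(OC)cc(C=O)cc2OC)c1 | intermediate
4 | 4-(3,5-dimethoxyphenoxy)-3,5-dimethoxyphenyl formate | COc1cc(OC)cc(Oc2c(OC)cc(OC=O)cc2OC)c1 | intermediate
5 | 4-(3,5-dimethoxyphenoxy)-3,5-dimethoxyphenol | COc1cc(OC)cc(Oc2c(OC)cc(O)cc2OC)c1 | intermediate
6 | squaric acid (3,4-dihydroxycyclobut-3-ene-1,2-dione) | OC1=C(O)C(=O)C1=O | starting material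
7 | squaryl dichloride (3,4-dichlorocyclobut-3-ene-1,2-dione) | O=C1C(=O)C(Cl)=C1Cl | intermediate
8 | 3-chloro-4-isopropoxycyclobut-3-ene-1,2-dione | CC(C)OC1=C(Cl)C(=O)C1=O | intermediate
9 | 3-[4-(3,5-dimethoxyphenoxy)-3,5-dimethoxyphenoxy]-4-isopropoxycyclobut-3-ene-1,2-dione | CC(C)OC1=C(Oc2cc(OC)c(Oc3cc(OC)cc(OC)c3)c(OC)c2)C(=O)C1=O | intermediate
10 | 2-[4-(3,5-dimethoxyphenoxy)-3,5-dimethoxyphenoxy]-4-hydroxy-3-isopropoxycyclobut-2-en-1-one (racemic) | O=C1C(Oc2cc(OC)c(Oc3cc(OC)cc(OC)c3)c(OC)c2)=C(OC(C)C)C1O | intermediate
11 | 4-chloro-2-[4-(3,5-dimethoxyphenoxy)-3,5-dimethoxyphenoxy]-3-isopropoxycyclobut-2-en-1-one (racemic) | O=C1C(Oc2cc(OC)c(Oc3cc(OC)cc(OC)c3)c(OC)c2)=C(OC(C)C)C1Cl | intermediate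
12 | tributyl(1-ethoxyvinyl)stannane | CCCC[Sn](CCCC)(CCCC)C(=C)OCC | starting material
13 | 2-[4-(3,5-dimethoxyphenoxy)-3,5-dimethoxyphenoxy]-4-(1-ethoxyvinyl)-3-isopropoxycyclobut-2-en-1-one (racemic) | O=C1C(Oc2cc(OC)c(Oc3cc(OC)cc(OC)c3)c(OC)c2)=C(OC(C)C)C1C(=C)OCC | intermediate
14 | (3E)-2-[4-(3,5-dimethoxyphenoxy)-3,5-dimethoxyphenoxy]-5-ethoxy-3-isopropoxyhexa-1,3,5-trien-1-one (ethoxyvinyl group cis to the ketene-bearing carbon) | O=C=C(Oc1cc(OC)c(Oc2cc(OC)cc(OC)c2)c(OC)c1)/C(OC(C)C)=C\C(=C)OCC | intermediate
15 | 2-[4-(3,5-dimethoxyphenoxy)-3,5-dimethoxyphenoxy]-5-ethoxy-3-isopropoxycyclohexa-2,4-dien-1-one | O=C1CC(OCC)=CC(OC(C)C)=C1Oc1cc(OC)c(Oc2cc(OC)cc(OC)c2)c(OC)c1 | intermediate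
16 | 2-[4-(3,5-dimethoxyphenoxy)-3,5-dimethoxyphenoxy]-5-ethoxy-3-isopropoxyphenol | CCOc1cc(O)c(Oc2cc(OC)c(Oc3cc(OC)cc(OC)c3)c(OC)c2)c(OC(C)C)c1 | intermediate
17 | 2-bromo-6-[4-(3,5-dimethoxyphenoxy)-3,5-dimethoxyphenoxy]-3-ethoxy-5-isopropoxyphenol | CCOc1cc(OC(C)C)c(Oc2cc(OC)c(Oc3cc(OC)cc(OC)c3)c(OC)c2)c(O)c1Br | intermediate
18 | 4-bromo-2-[4-(3,5-dihydroxyphenoxy)-3,5-dihydroxyphenoxy]benzene-1,3,5-triol | Oc1cc(O)cc(Oc2c(O)cc(Oc3c(O)cc(O)c(Br)c3O)cc2O)c1 | target

## Step count and least certain steps

Total: 10 steps. Longest linear sequence: 8 steps (steps 3 to 10 from squaric acid 6, or steps 1, 2 and 5 to 10 from aldehyde 1).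

**Step 8 (key step).** The most likely failures are ionisation of the chloride with loss of the aryloxy group before palladium inserts, protodestannylation of the acid-sensitive alkoxyvinylstannane by the phenol as it forms, and capture of the ketene by that phenol in competition with the 6π closure. The fallback gives up the squarate construction of ring C and sets out from phenol 5. A CuI-catalysed Ullmann coupling (picolinic acid, Cs2CO3, NMP, 120 °C) with an excess of the readily available, symmetrical 2,4-dibromo-1,3,5-trimethoxybenzene F1, whose two bromines are equivalent, would give 2-bromo-4-[4-(3,5-dimethoxyphenoxy)-3,5-dimethoxyphenoxy]-1,3,5-trimethoxybenzene F2. This is a demanding aryl ether coupling of a type long used for permethylated phlorethols. BBr3 in CH2Cl2 would then cleave the seven methyl ethers, and the sequence comes back at 18.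

**Step 6.** Hydride may not discriminate enough between the two carbonyls, or may add in conjugate fashion with expulsion of the aryloxide. The fallback makes the regiochemistry a matter of mechanism and sets out from 7 and 5. Two equivalents of 5 with i-Pr2NEt would give the symmetrical 3,4-bis[4-(3,5-dimethoxyphenoxy)-3,5-dimethoxyphenoxy]cyclobut-3-ene-1,2-dione F3, whose reduction with LiAlH(Ot-Bu)3 has no regiochemical issue. It gives 2,3-bis[4-(3,5-dimethoxyphenoxy)-3,5-dimethoxyphenoxy]-4-hydroxycyclobut-2-en-1-one F4. Only the aryloxy group β to the carbonyl of F4 is open to addition–elimination, so exchange with isopropanol and i-Pr2NEt at room temperature would release one equivalent of 5 and return to the route at 10.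

**Step 7.** The chloride may ionise during its formation or isolation, with allylic transposition or hydrolytic loss of the aryloxy group. The fallback replaces the halide by a non-ionising allylic ester and sets out from 10. Acetylation (Ac2O, pyridine, DMAP) would give 3-[4-(3,5-dimethoxyphenoxy)-3,5-dimethoxyphenoxy]-2-isopropoxy-4-oxocyclobut-2-en-1-yl acetate F5. This would be coupled with 12 under allylic-acetate Stille conditions (Pd2(dba)3, LiCl, DMF, then heat), passing through 13, 14 and 15 and coming back at 16.

**Step 9.** Rings A and B are phloroglucinol-type triethers, so bromination could spill onto them or go twice on ring C. The fallback widens the reactivity gap before brominating and sets out from 16. BCl3 in CH2Cl2 (−78 to 0 °C) cleaves aryl isopropyl ethers selectively and would give the symmetrical 2-[4-(3,5-dimethoxyphenoxy)-3,5-dimethoxyphenoxy]-5-ethoxybenzene-1,3-diol F6, in which ring C has two free hydroxyls and two equivalent open positions. One equivalent of NBS at −78 °C would give 4-bromo-2-[4-(3,5-dimethoxyphenoxy)-3,5-dimethoxyphenoxy]-5-ethoxybenzene-1,3-diol F7, and BBr3 would then cleave the remaining ethers, coming back at 18.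

**Step 10.** Six ethers must be cleaved. Incomplete dealkylation, acid-promoted loss or migration of bromine on the fully activated ring C during the HBr-rich quench, and air oxidation of the heptaphenol during purification are the likely problems. The fallback changes isolation to capture and release and sets out from 17. After BBr3 the crude product would be acetylated directly (Ac2O, pyridine) to 4-bromo-2-[4-(3,5-diacetoxyphenoxy)-3,5-diacetoxyphenoxy]benzene-1,3,5-triyl triacetate F8. This is stable to air and silica and separable from partly dealkylated material. Methanolysis under argon with HCl generated from acetyl chloride in methanol would then release 18.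

## Further compounds

F1 | step 8 | 2,4-dibromo-1,3,5-trimethoxybenzene | COc1cc(OC)c(Br)c(OC)c1Br
F2 | step 8 | 2-bromo-4-[4-(3,5-dimethoxyphenoxy)-3,5-dimethoxyphenoxy]-1,3,5-trimethoxybenzene | COc1cc(OC)cc(Oc2c(OC)cc(Oc3c(OC)cc(OC)c(Br)c3OC)cc2OC)c1
F3 | step 6 | 3,4-bis[4-(3,5-dimethoxyphenoxy)-3,5-dimethoxyphenoxy]cyclobut-3-ene-1,2-dione | O=C1C(=O)C(Oc2cc(OC)c(Oc3cc(OC)cc(OC)c3)c(OC)c2)=C1Oc1cc(OC)c(Oc2cc(OC)cc(OC)c2)c(OC)c1
F4 | step 6 | 2,3-bis[4-(3,5-dimethoxyphenoxy)-3,5-dimethoxyphenoxy]-4-hydroxycyclobut-2-en-1-one (racemic) | O=C1C(Oc2cc(OC)c(Oc3cc(OC)cc(OC)c3)c(OC)c2)=C(Oc2cc(OC)c(Oc3cc(OC)cc(OC)c3)c(OC)c2)C1O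
F5 | step 7 | 3-[4-(3,5-dimethoxyphenoxy)-3,5-dimethoxyphenoxy]-2-isopropoxy-4-oxocyclobut-2-en-1-yl acetate (racemic) | CC(=O)OC1C(=O)C(Oc2cc(OC)c(Oc3cc(OC)cc(OC)c3)c(OC)c2)=C1OC(C)C
F6 | step 9 | 2-[4-(3,5-dimethoxyphenoxy)-3,5-dimethoxyphenoxy]-5-ethoxybenzene-1,3-diol | CCOc1cc(O)c(Oc2cc(OC)c(Oc3cc(OC)cc(OC)c3)c(OC)c2)c(O)c1
F7 | step 9 | 4-bromo-2-[4-(3,5-dimethoxyphenoxy)-3,5-dimethoxyphenoxy]-5-ethoxybenzene-1,3-diol | CCOc1cc(O)c(Oc2cc(OC)c(Oc3cc(OC)cc(OC)c3)c(OC)c2)c(O)c1Br
F8 | step 10 | 4-bromo-2-[4-(3,5-diacetoxyphenoxy)-3,5-diacetoxyphenoxy]benzene-1,3,5-triyl triacetate | CC(=O)Oc1cc(OC(C)=O)cc(Oc2c(OC(C)=O)cc(Oc3c(OC(C)=O)cc(OC(C)=O)c(Br)c3OC(C)=O)cc2OC(C)=O)c1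
A1 | alternative 1 | 1-methoxy-1,3-bis(trimethylsilyloxy)buta-1,3-diene | COC(O[Si](C)(C)C)=CC(=C)O[Si](C)(C)C
A2 | alternative 1 | methyl 3-[4-(benzyloxy)-2,6-dimethoxyphenoxy]prop-2-ynoate | COC(=O)C#COc1c(OC)cc(OCc2ccccc2)cc1OC
A3 | alternative 1 | methyl 2-[4-(benzyloxy)-2,6-dimethoxyphenoxy]-4,6-dihydroxybenzoate | COC(=O)c1c(O)cc(O)cc1Oc1c(OC)cc(OCc2ccccc2)cc1OC
A4 | alternative 2 | 3-bromo-2,4,6-trimethoxyphenol | Oc1c(OC)c(Br)c(OC)cc1OC
A5 | alternative 2 | methyl (2E)-3-(3-bromo-2,4,6-trimethoxyphenoxy)-6-(3,5-dimethoxyphenoxy)-5-oxohex-2-enoate | COC(=O)/C=C(/Oc1c(OC)cc(OC)c(Br)c1OC)CC(=O)COc1cc(OC)cc(OC)c1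
A6 | alternative 2 | 5-(3-bromo-2,4,6-trimethoxyphenoxy)-2-(3,5-dimethoxyphenoxy)benzene-1,3-diol | COc1cc(OC)cc(Oc2c(O)cc(Oc3c(OC)cc(OC)c(Br)c3OC)cc2O)c1
A7 | alternative 3 | dimethyl 2-[4-(3,5-dimethoxyphenoxy)-3,5-dimethoxyphenoxy]propanedioate | COC(=O)C(Oc1cc(OC)c(Oc2cc(OC)cc(OC)c2)c(OC)c1)C(=O)OC
A8 | alternative 3 | dimethyl 3-oxopentanedioate | COC(=O)CC(=O)CC(=O)OC
A9 | alternative 3 | dimethyl 5-[4-(3,5-dimethoxyphenoxy)-3,5-dimethoxyphenoxy]-2,4,6-trihydroxybenzene-1,3-dicarboxylate | COC(=O)c1c(O)c(Oc2cc(OC)c(Oc3cc(OC)cc(OC)c3)c(OC)c2)c(O)c(C(=O)OC)c1O
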